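The data stem from a simulated flask with made-up constants; the scatter is artificial.

The leftover is what I read first: in Thursday's run at 2.50 h, 36.6% of the charge has left the starting material, yet 9.9% stands as target, and I book the rest as over-reaction product.

| flask | starting material | solid reagent | remark | time |
|---|---|---|---|---|
| Thursday's | 0.10 M | 3 equiv | run made earlier |  |
| Tuesday's | 0.42 M | 3 equiv | run made earlier |  |
| Sunday's | 0.21 M | 4.5 equiv | run made earlier |  |
| gamma | 0.21 M | 3.00 equiv |  | 3.0 h |
| alpha | 0.21 M | 3.00 equiv |  | 2.0 h |

| run | time / h | target / % | starting material / % |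
|---|---|---|---|
| Thursday's | 0.333 | 1.8 | 98.0 |
| Thursday's | 0.833 | 5.5 | 90.9 |
| Thursday's | 1.50 | 9.4 | 79.9 |
| Thursday's | 2.50 | 9.9 | 63.4 |
| Tuesday's | 0.333 | 0.9 | 97.8 |
| Tuesday's | 0.833 | 4.1 | 94.4 |
| Tuesday's | 1.50 | 5.7 | 87.3 |
| Tuesday's | 2.50 | 6.8 | 76.1 |
| Sunday's | 0.333 | 1.1 | 98.3 |
| Sunday's | 0.833 | 4.7 | 89.6 |
| Sunday's | 1.50 | 8.7 | 82.2 |
| Sunday's | 2.50 | 10.2 | 67.3 |

(each reading ± 1 percentage point)

- solid, in amounts per volume of the solution: solid reagent
- the earlier runs were read with a standard deviation of 1 percentage point
- at the start none of the solid reagent is in solution

- which of the two there is more of at the end, gamma (target / over-reaction product)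
- which of the two there is more of at the end, alpha (target / over-reaction product)
- amount of target at the end, in percent of the starting material charged, gamma
- amount of target at the end, in percent of the starting material charged, alpha

So target is a way station, and I solve it at both ends and join. At the start it holds nothing. Late it climbs slowly, so what arrives nearly equals what leaves. In Sunday's run from 1.50 h to 2.50 h, starting material falls 15 percentage points over a mean target of 9.45%, which gives 1.58 h⁻¹. Thursday's and Tuesday's runs bracket the 0.21 M of alpha and gamma at the same equivalents, and over that window they lose a mean 0.139 h⁻¹ as a fraction of the charge. Dividing gives a plateau near 8.80%.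

The weak link is that this rests on one run, in which target still climbs. So I reforge it: the drain constant, the fraction of the target leaving per hour, is arrival minus accumulation over what stands, pooled across the earlier runs, 1.56 h⁻¹. The plateau, arrival over drain constant as in the steady-state treatment of an intermediate, becomes 8.89%, approached with a time of 0.642 h, shorter than alpha's 2.0 h. Joining the ends, I commit to 8.49% target for alpha and 8.81% for gamma. Carrying the mean loss from 2.50 h back to alpha's time and on to gamma's leaves about 14.8% over-reaction product in alpha and 28.4% in gamma, more than target in both.

The forecast, close to this, says 8.5% for alpha and 9% for gamma, with over-reaction product ahead in both, and holds that “The second step is clearly faster than the first”.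

The flasks give 9.04% target and 15.1% over-reaction product in alpha, 9.27% and 28.1% in gamma.

    solid reagent ⇌ partner, rate k1*(cs1 - [partner]) while solid is left; crystals form when [partner] > cs1 (solubility = 0.140 M, k = 0.610 h⁻¹)
    starting material + partner ⇌ isomer of the product (K = 73.0 L mol⁻¹, k = 0.0870 L mol⁻¹ h⁻¹)
    target → over-reaction product (k = 1.40 h⁻¹)
    starting material + partner ⇌ target (K = 3.50 L mol⁻¹, k = 5.70 L mol⁻¹ h⁻¹)

In gamma at 3.00 h, target is made 0.966 times as fast as it is used up, each step taken net, and its half-life against turning into over-reaction product, 0.50 h, is shorter than the 3.0 h of the run. The drain constant times gamma's target gives 0.145 h⁻¹, against a fall of starting material of 0.137 h⁻¹ from alpha at 2.0 h to gamma at 3.0 h, the two flasks being charged alike. Gamma's fall of starting material from 3.0 h until 5.0 h, divided by the drain constant, gives 7.22% target, and gamma read at 5.0 h holds 7.39%.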